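The disconnection on which everything rests is the C9–C10 bond of the cyclopentenone (ring C8–C12, prostanoid numbering). C12 carries two two-carbon arms: C8–C9 inside the ring and C13–C14 at the start of the octenyl chain. In a mirror-symmetric dialdehyde both arms are formylmethyl groups beside the C10≡C11 alkyne. A chiral cationic rhodium catalyst adds the formyl C–H of one enantiotopic arm across the alkyne (trans-hydroacylation), closing the ring and fixing C12 in one operation. The C10 silyl group is then exchanged for bromine, the spared arm becomes the (Z)-octenyl chain by Wittig olefination, and an aldol condensation at C8 attaches the dienoate chain before acetylation.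

Key step: step 4

Remark: atom labels follow prostanoid numbering (C1 ester carbon, C8–C12 ring, C13–C20 octenyl chain); the sense in which the rhodium catalyst selects between the two arms cannot be assigned beforehand, so the first run settles which enantiomer of the ligand is taken.

Step 1
Reactants: 1 ethyl 3-(trimethylsilyl)prop-2-ynoate; 2 allylmagnesium bromide
Product: 4 4-[(trimethylsilyl)ethynyl]hepta-1,6-dien-4-ol, via 1-(trimethylsilyl)hex-5-en-1-yn-3-one 3 (not isolated)
Conditions: 2 (2.3 equiv), THF, −78 °C to 0 °C; aq. NH4Cl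
Reagents that add atoms: none
Why: Double Grignard addition to an ester: allylmagnesium bromide adds 1,2 to the silyl ynoate, the ynone 3 formed in the flask is more electrophilic than 1 and takes up the second allyl group at once, and C12 stays prochiral because both allyl groups are alike.

Step 2
Reactants: 4 4-[(trimethylsilyl)ethynyl]hepta-1,6-dien-4-ol
Product: 5 triethyl({4-[(trimethylsilyl)ethynyl]hepta-1,6-dien-4-yl}oxy)silane
Conditions: Et3SiOTf, 2,6-lutidine, CH2Cl2, 0 °C
Reagents that add atoms: triethylsilyl trifluoromethanesulfonate, CC[Si](CC)(CC)OS(=O)(=O)C(F)(F)F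
Why: Silylation of a tertiary alcohol with a silyl triflate and a hindered pyridine base is reliable and masks the oxygen that would otherwise sit β to two aldehydes as a free hydroxyl.

Step 3
Reactants: 5 triethyl({4-[(trimethylsilyl)ethynyl]hepta-1,6-dien-4-yl}oxy)silane
Product: 7 3-[(triethylsilyl)oxy]-3-[(trimethylsilyl)ethynyl]pentanedial, via bis-ozonide 6 (not isolated)
Conditions: O3, CH2Cl2, −78 °C (stopped at first excess); then PPh3, −78 °C to rt
Reagents that add atoms: ozone, [O-][O+]=O
Why: Ozonolysis with reductive work-up cleaves both terminal alkenes, which react with ozone far faster than the silylated alkyne, and should give the mirror-symmetric dialdehyde without touching the silyl ether.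

Step 4
Reactants: 7 3-[(triethylsilyl)oxy]-3-[(trimethylsilyl)ethynyl]pentanedial
Product: 8 2-[(1S)-4-oxo-1-[(triethylsilyl)oxy]-3-(trimethylsilyl)cyclopent-2-en-1-yl]acetaldehyde
Conditions: [Rh(i-Pr-DuPhos)]BF4 (10 mol %; made from [Rh(nbd)2]BF4, H2 and whichever enantiomer of the ligand leads to (S)-8), acetone, rt
Reagents that add atoms: none
Why: Oxidative addition of the formyl C9–H bond to cationic monovalent rhodium, insertion of the tethered C10≡C11 alkyne with net trans delivery of hydrogen to C11 and rhodium to the silyl-bearing C10, and C9–C10 reductive elimination should release the cyclopentenone. The closest known reaction type is the rhodium-catalysed intramolecular trans-hydroacylation of 4-alkynals, including its enantioselective kinetic resolution and desymmetrisation of 3-alkoxy-4-alkynals with chiral bisphosphines. The ring C8–C9–C10–C11–C12 closes in a formal 5-endo-dig mode through a six-membered rhodacycle. C12 becomes the only stereocentre because the catalyst chooses between the two enantiotopic formylmethyl arms: the arm that cyclises becomes C8–C9, the other stays as the C13–C14 aldehyde, and the chiral bisphospholane is the controlling element, just as it distinguishes the enantiomers of a racemic 3-alkoxy-4-alkynal. The step needs arm selection, five-ring (trans) over four-ring (cis) closure and alkyne over formyl insertion; the ligand governs the first two, the silyl group directs rhodium to C10, and alkyne insertion is much faster than carbonyl insertion at room temperature.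

Step 5
Reactants: 8 2-[(1S)-4-oxo-1-[(triethylsilyl)oxy]-3-(trimethylsilyl)cyclopent-2-en-1-yl]acetaldehyde
Product: 9 2-[(1S)-3-bromo-4-oxo-1-[(triethylsilyl)oxy]cyclopent-2-en-1-yl]acetaldehyde
Conditions: Br2 (1.05 equiv), CH2Cl2, −78 °C to 0 °C; aq. Na2S2O3/NaHCO3
Reagents that add atoms: bromine, BrBr
Why: Electrophilic ipso-bromodesilylation of a vinylsilane: bromine attacks the silicon-bearing C10, the positive charge at C11 is stabilised β to silicon, and loss of the silyl group restores the C10=C11 double bond with bromine in place of silicon, while no other alkene is present and the aldehyde is not enolised at low temperature.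

Step 6
Reactants: 9 2-[(1S)-3-bromo-4-oxo-1-[(triethylsilyl)oxy]cyclopent-2-en-1-yl]acetaldehyde; 10 hexyltriphenylphosphonium bromide
Product: 12 (4S)-2-bromo-4-[(2Z)-oct-2-en-1-yl]-4-[(triethylsilyl)oxy]cyclopent-2-en-1-one, via hexylidenetriphenylphosphorane 11 (not isolated)
Conditions: 10, NaN(SiMe3)2, THF, 0 °C; then 9, −78 °C to rt
Reagents that add atoms: none
Why: Wittig olefination with a non-stabilised ylide under salt-free conditions should give the (Z)-alkene C14=C15 through the kinetically favoured cis-oxaphosphetane, and the aldehyde reacts at −78 °C well before the hindered conjugated ketone.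

Step 7
Reactants: 13 methyl hex-5-enoate; 14 (E)-but-2-enal
Product: 15 methyl (5E)-7-oxohept-5-enoate
Conditions: second-generation Hoveyda–Grubbs catalyst (2 mol %), 14 (5 equiv), CH2Cl2, 40 °C
Reagents that add atoms: none
Why: Olefin cross-metathesis of a terminal alkene with an excess of an electron-poor enal is selective for the cross product and should give the (E)-enal, the thermodynamically favoured isomer.

Step 8
Reactants: 12 (4S)-2-bromo-4-[(2Z)-oct-2-en-1-yl]-4-[(triethylsilyl)oxy]cyclopent-2-en-1-one; 15 methyl (5E)-7-oxohept-5-enoate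
Product: 17 methyl (5E)-7-{(5S)-3-bromo-5-[(2Z)-oct-2-en-1-yl]-2-oxo-5-[(triethylsilyl)oxy]cyclopent-3-en-1-yl}-7-hydroxyhept-5-enoate (C7/C8 epimer mixture), via lithium dienolate 16 (not isolated)
Conditions: LiN(i-Pr)2, THF, −78 °C; then 15, −78 °C; aq. NH4Cl
Reagents that add atoms: none
Why: Directed aldol addition: C8 is the only enolisable position of 12 because C12 is fully substituted, the lithium dienolate adds 1,2 to the enal at −78 °C, loss of the silyloxy group from the enolate is blocked because it would give a cyclopentadienone, and the new centres C7 and C8 need no control since both are removed in step 10.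

Step 9
Reactants: 17 methyl (5E)-7-{(5S)-3-bromo-5-[(2Z)-oct-2-en-1-yl]-2-oxo-5-[(triethylsilyl)oxy]cyclopent-3-en-1-yl}-7-hydroxyhept-5-enoate
Product: 18 methyl (5E)-7-{(5S)-3-bromo-5-hydroxy-5-[(2Z)-oct-2-en-1-yl]-2-oxocyclopent-3-en-1-yl}-7-hydroxyhept-5-enoate (C7/C8 epimer mixture)
Conditions: HF·pyridine, pyridine, THF, 0 °C to rt
Reagents that add atoms: none
Why: Fluoride-induced cleavage of the triethylsilyl ether with buffered HF·pyridine should leave the methyl ester, the β-hydroxy ketone and the bromoenone untouched.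

Step 10
Reactants: 18 methyl (5E)-7-{(5S)-3-bromo-5-hydroxy-5-[(2Z)-oct-2-en-1-yl]-2-oxocyclopent-3-en-1-yl}-7-hydroxyhept-5-enoate
Product: 21 methyl (5E,7E,12R,14Z)-12-acetoxy-10-bromo-9-oxoprosta-5,7,10,14-tetraen-1-oate, via C7 acetate 19 (not isolated), via 12-hydroxy dienone 20 (not isolated)
Conditions: Ac2O (excess), DMAP, Et3N, CH2Cl2, rt
Reagents that add atoms: acetic anhydride, CC(=O)OC(C)=O
Why: DMAP-catalysed acetylation makes the allylic C7 acetate, which is lost by E1cB elimination through the C8 enolate to give the conjugated dienone, expected mainly with the more stable 7E geometry (C6 anti to the C9 carbonyl), and the same reagent then acetylates the tertiary C12 hydroxyl without touching the stereocentre.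

Compound list
1 | ethyl 3-(trimethylsilyl)prop-2-ynoate | CCOC(=O)C#C[Si](C)(C)C | starting material
2 | allylmagnesium bromide | C=CC[Mg]Br | starting material
3 | 1-(trimethylsilyl)hex-5-en-1-yn-3-one (not isolated) | C=CCC(=O)C#C[Si](C)(C)C | intermediate
4 | 4-[(trimethylsilyl)ethynyl]hepta-1,6-dien-4-ol | C=CCC(O)(CC=C)C#C[Si](C)(C)C | intermediate
5 | triethyl({4-[(trimethylsilyl)ethynyl]hepta-1,6-dien-4-yl}oxy)silane | C=CCC(O[Si](CC)(CC)CC)(CC=C)C#C[Si](C)(C)C | intermediate
6 | bis-ozonide of 5, two 1,2,4-trioxolan-3-ylmethyl groups on the carbinol carbon (not isolated) | C[Si](C)(C)C#CC(O[Si](CC)(CC)CC)(CC1OCOO1)CC1OCOO1 | intermediate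
7 | 3-[(triethylsilyl)oxy]-3-[(trimethylsilyl)ethynyl]pentanedial | O=CCC(O[Si](CC)(CC)CC)(CC=O)C#C[Si](C)(C)C | intermediate
8 | 2-[(1S)-4-oxo-1-[(triethylsilyl)oxy]-3-(trimethylsilyl)cyclopent-2-en-1-yl]acetaldehyde | O=CC[C@@]1(O[Si](CC)(CC)CC)C=C([Si](C)(C)C)C(=O)C1 | intermediate
9 | 2-[(1S)-3-bromo-4-oxo-1-[(triethylsilyl)oxy]cyclopent-2-en-1-yl]acetaldehyde | O=CC[C@@]1(O[Si](CC)(CC)CC)C=C(Br)C(=O)C1 | intermediate
10 | hexyltriphenylphosphonium bromide | CCCCCC[P+](c1ccccc1)(c1ccccc1)c1ccccc1.[Br-] | starting material
11 | hexylidenetriphenylphosphorane (not isolated) | CCCCCC=P(c1ccccc1)(c1ccccc1)c1ccccc1 | intermediate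
12 | (4S)-2-bromo-4-[(2Z)-oct-2-en-1-yl]-4-[(triethylsilyl)oxy]cyclopent-2-en-1-one | CCCCC/C=C\C[C@@]1(O[Si](CC)(CC)CC)C=C(Br)C(=O)C1 | intermediate
13 | methyl hex-5-enoate | C=CCCCC(=O)OC | starting material
14 | (E)-but-2-enal | C/C=C/C=O | starting material
15 | methyl (5E)-7-oxohept-5-enoate | O=C/C=C/CCCC(=O)OC | intermediate
16 | lithium dienolate of 12, O-lithiated at C9 with C8=C9 double bond (not isolated) | CCCCC/C=C\C[C@@]1(O[Si](CC)(CC)CC)C=C(Br)C(O[Li])=C1 | intermediate
17 | methyl (5E)-7-{(5S)-3-bromo-5-[(2Z)-oct-2-en-1-yl]-2-oxo-5-[(triethylsilyl)oxy]cyclopent-3-en-1-yl}-7-hydroxyhept-5-enoate, C7/C8 epimer mixture | CCCCC/C=C\C[C@@]1(O[Si](CC)(CC)CC)C=C(Br)C(=O)C1C(O)/C=C/CCCC(=O)OC | intermediate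
18 | methyl (5E)-7-{(5S)-3-bromo-5-hydroxy-5-[(2Z)-oct-2-en-1-yl]-2-oxocyclopent-3-en-1-yl}-7-hydroxyhept-5-enoate, C7/C8 epimer mixture | CCCCC/C=C\C[C@@]1(O)C=C(Br)C(=O)C1C(O)/C=C/CCCC(=O)OC | intermediate
19 | C7 acetate of 18 (not isolated) | CCCCC/C=C\C[C@@]1(O)C=C(Br)C(=O)C1C(OC(C)=O)/C=C/CCCC(=O)OC | intermediate
20 | methyl (5E,7E,12R,14Z)-10-bromo-12-hydroxy-9-oxoprosta-5,7,10,14-tetraen-1-oate (not isolated) | CCCCC/C=C\C[C@@]1(O)C=C(Br)C(=O)/C1=C/C=C/CCCC(=O)OC | intermediate
21 | methyl (5E,7E,12R,14Z)-12-acetoxy-10-bromo-9-oxoprosta-5,7,10,14-tetraen-1-oate | CCCCC/C=C\C[C@@]1(OC(C)=O)C=C(Br)C(=O)/C1=C/C=C/CCCC(=O)OC | target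

Total step count: 10. Longest linear sequence: 9 steps (steps 1–6 and 8–10); step 7 makes the side-chain aldehyde separately.

Steps most likely to fail

Step 4. The catalyst may discriminate poorly between the two formylmethyl arms, so that the enantiomeric purity is low, and cis-addition (four-ring ketone) or insertion of the second formyl group (lactone) may compete. The fallback sets out from 7 and returns at 8. Dialdehyde 7 is cyclised with the achiral catalyst [Rh(dppe)]2(BF4)2 in acetone to racemic 2-[4-oxo-1-(triethylsilyloxy)-3-(trimethylsilyl)cyclopent-2-en-1-yl]acetaldehyde F1. Condensation of its aldehyde with (1R,2R)-N,N'-dimethyl-1,2-diphenylethane-1,2-diamine (molecular sieves, Et2O) should give two diastereomeric imidazolidines. The one built on the (S)-configured ring, (4S)-4-{[(4R,5R)-1,3-dimethyl-4,5-diphenylimidazolidin-2-yl]methyl}-4-[(triethylsilyl)oxy]-2-(trimethylsilyl)cyclopent-2-en-1-one F2, is separated by chromatography or crystallisation and hydrolysed with dilute aqueous HCl/Et2O at 0 °C to 8.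

Step 6. The basic ylide may deprotonate next to the aldehyde, with loss of the β-silyloxy group, or attack the bromoenone instead of olefinating. The fallback sets out from 9 and returns at 12. Non-basic methylenation of the aldehyde with Zn, CH2Br2 and TiCl4 (THF/CH2Cl2, 0 °C), which is selective for aldehydes over ketones, should give (4S)-2-bromo-4-(prop-2-en-1-yl)-4-[(triethylsilyl)oxy]cyclopent-2-en-1-one F3. Z-selective cross-metathesis of F3 with hept-1-ene (cyclometalated ruthenium Z-selective Grubbs catalyst, THF, 35 °C) then gives 12; the hindered, electron-poor C10=C11 double bond should take no part.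

Step 8. Proton exchange between the lithium dienolate and the enolisable enal, or conjugate addition of the dienolate to unreacted bromoenone, may stall the aldol addition. The fallback sets out from 12 and returns at 17. Soft enolisation with Me3SiOTf and Et3N (CH2Cl2, 0 °C) should give the silyl dienol ether triethyl({(1S)-3-bromo-1-[(2Z)-oct-2-en-1-yl]-4-[(trimethylsilyl)oxy]cyclopenta-2,4-dien-1-yl}oxy)silane F4. A Mukaiyama aldol addition of F4 to 15 promoted by BF3·OEt2 at −78 °C gives 17 after aqueous work-up.

Further compounds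
F1 | step 4 | racemic 2-[4-oxo-1-(triethylsilyloxy)-3-(trimethylsilyl)cyclopent-2-en-1-yl]acetaldehyde | O=CCC1(O[Si](CC)(CC)CC)C=C([Si](C)(C)C)C(=O)C1
F2 | step 4 | (4S)-4-{[(4R,5R)-1,3-dimethyl-4,5-diphenylimidazolidin-2-yl]methyl}-4-[(triethylsilyl)oxy]-2-(trimethylsilyl)cyclopent-2-en-1-one | CN1[C@H](c2ccccc2)[C@@H](c2ccccc2)N(C)C1C[C@@]1(O[Si](CC)(CC)CC)C=C([Si](C)(C)C)C(=O)C1
F3 | step 6 | (4S)-2-bromo-4-(prop-2-en-1-yl)-4-[(triethylsilyl)oxy]cyclopent-2-en-1-one | C=CC[C@@]1(O[Si](CC)(CC)CC)C=C(Br)C(=O)C1
F4 | step 8 | triethyl({(1S)-3-bromo-1-[(2Z)-oct-2-en-1-yl]-4-[(trimethylsilyl)oxy]cyclopenta-2,4-dien-1-yl}oxy)silane | CCCCC/C=C\C[C@@]1(O[Si](CC)(CC)CC)C=C(Br)C(O[Si](C)(C)C)=C1
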